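(The earlier runs and the new flask stem from a simulated flask for an exercise, and the scatter is random.)

If target followed the catalyst charge in simple proportion, the Thursday's run, with 6.00 × 10⁻⁵ M of free catalyst against 3.00 × 10⁻⁴ M in the Friday's run, could be read from the Friday's run by one division.

| flask | starting material | partner | free catalyst | target | time |
|---|---|---|---|---|---|
| Friday's | 0.150 M | 0.225 M | 3.00 × 10⁻⁴ M |  |  |
| Monday's | 0.0750 M | 0.150 M | 3.00 × 10⁻⁴ M |  |  |
| Wednesday's | 0.150 M | 0.340 M | 3.00 × 10⁻⁴ M |  |  |
| Sunday's | 0.150 M | 0.225 M | 3.00 × 10⁻⁴ M | 0.0450 M |  |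
| Thursday's | 0.150 M | 0.225 M | 6.00 × 10⁻⁵ M |  | 10 min |

- Friday's run (time / min: [target] / M): 0.40: 0.0122; 0.63: 0.0185; 1.0: 0.0272; 1.6: 0.0382; 2.5: 0.0498; 4.0: 0.0636; 6.3: 0.0734; 10: 0.0806
- Monday's run (time / min: [target] / M): 0.40: 0.0042; 0.63: 0.0057; 1.0: 0.0099; 1.6: 0.0138; 2.5: 0.0193; 4.0: 0.0251; 6.3: 0.0304; 10: 0.0355
- Wednesday's run (time / min: [target] / M): 0.40: 0.0191; 0.63: 0.0269; 1.0: 0.0382; 1.6: 0.0531; 2.5: 0.0675; 4.0: 0.0814; 6.3: 0.0902; 10: 0.0922
- Sunday's run (time / min: [target] / M): 0.40: 0.0566; 0.63: 0.0629; 1.0: 0.0707; 1.6: 0.0809; 2.5: 0.0922; 4.0: 0.1036; 6.3: 0.1121; 10: 0.1168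

(scatter of a reading: 4 × 10⁻⁴ M)

- how the opening rate goes with [starting material] round the charge of the Friday's run: the exponent of the rate at two percent of starting material gone to target (one fixed amount of target, the same in the runs compared)
- how the opening rate goes with [partner] round the charge of the Friday's run: the exponent of the rate at two percent of starting material gone to target
- target in the Thursday's run at 10 min, as a share of the starting material charged

- Overall: starting material + partner -> target, with free catalyst as catalyst.
- Constant volume, constant temperature.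
- An order is taken over about fifteen percent of the charge, up and down.

By 10 min the Friday's run has reached 4.36 M⁻¹ of exposure, the time integral of rate divided by [starting material][partner], got from one target reading through the second-order integrated law. Exposure gathers the catalyst's working history into one number. In the Friday's run it grows by 0.950 M⁻¹ in the first 1.0 min, but its growth per minute falls from 0.950 M⁻¹ min⁻¹ to 0.180 M⁻¹ min⁻¹ over the last interval.

Now the question turned round. Exposure proportional to charge gives 0.873 M⁻¹ on Thursday, and the law run backwards gives 16.9% target. The opposite outcome, exposure indifferent to charge, repeats the Friday's 53.7%. The Friday's, Monday's, Wednesday's and Sunday's runs carry one catalyst charge, so the readings give no exponent between those ends. The reckoning here takes the exponent 0.5, a judgement and not a reading: exposure 1.95 M⁻¹, target 32.1%.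

The forecast gives orders of 0.97 (0.8 to 1.12) and 1.1 (0.92 to 1.3) and 17% (14% to 22%) for Thursday, adding “That catalyst order is untested”, and that share is lower than the one reckoned here.

The flask gives orders of 1.0 and 1.0, and 30.9% in the Thursday's run.

    2 free catalyst ⇌ catalyst dimer, settled at all times (5050 M⁻¹)
    free catalyst + starting material + partner → target + free catalyst (7920 M⁻² min⁻¹)
    target + partner → side product (0.1380 M⁻¹ min⁻¹)
    2 free catalyst → 2 spent catalyst (1950 M⁻¹ min⁻¹)

Free catalyst pairs to catalyst dimer with a constant of 5050 M⁻¹. The Thursday's 30.9% is an exposure of 1.85 M⁻¹, which against the Friday's 4.36 M⁻¹ makes an exponent of 0.532 in catalyst charge. The Wednesday's run, at the Friday's catalyst charge and with target counted without side product, reads 3.35 M⁻¹ of exposure at 10 min.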